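**Retrosynthetic overview**

1. The target is the malonic acid diester of two molecules of (5S,9S,10S)-labda-7,13E-dien-15-ol (labdane numbering: ring A = C1–C5 and C10; ring B = C5–C10; C17 on C8; side chain C11–C15 on C9); the two ester C–O bonds are cut last.
2. The E-C13=C14–C15 allylic alcohol comes from a terminal C13≡C14 alkyne (zirconium-catalysed methylalumination, then formaldehyde), and C7=C8 comes from a C7 ketone through its C7=C8 enol triflate.
3. Key disconnection: ring B is made from a cyclobutanol ring (C7, C6, C5, C10) by a radical two-carbon ring expansion that inserts C8 and C9 of an alkenyl group on C7 between C7 and C10, forming the C9–C10 bond and the C9 and C10 stereocentres.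
4. Enabling feature: in ring B, C7 and the methyl-bearing quaternary C10 are linked on one side by C6–C5 and on the other by C8(CH3)–C9, so a C7–O radical can release C10 as a tertiary radical and the C8=C9 enone can take it back 6-endo; the oxygen left on C7 marks where the C7=C8 double bond goes.
5. Ring order: ring A and the four-membered ring form together in one auxiliary-controlled intramolecular keteniminium–alkene [2+2] cycloaddition of an acyclic amide (sets C5), then ring B by the ring expansion.

Key step: step 12

Assumption: (2R,5R)-2,5-dimethylpyrrolidine is taken to direct the cycloaddition to the (1S,6R) ketone; if the sense of induction is the opposite, the (2S,5S) amine is used and nothing else changes.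

**Route**

Step 1
Reactants: 1 isobutyronitrile; 2 1-bromo-3-chloropropane
Product: 4 5-chloro-2,2-dimethylpentanenitrile, via lithiated isobutyronitrile 3 (not isolated)
Conditions: LiN(i-Pr)2, THF, −78 °C; then 2, −78 °C → rt
Reagents that add atoms: none
Why: SN2 alkylation of the lithiated nitrile at the bromide end of the dihalide should build the gem-dimethyl quaternary carbon (C4) carrying the C3–C1 chain; no stereocentre is formed.

Step 2
Reactants: 4 5-chloro-2,2-dimethylpentanenitrile
Product: 6 5-chloro-2,2-dimethylpentanal, via N-aluminated aldimine 5 (not isolated)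
Conditions: i-Bu2AlH, CH2Cl2, −78 °C; then 1 M HCl
Reagents that add atoms: water, O
Why: Partial reduction of a nitrile with i-Bu2AlH stops at the aluminated aldimine, which hydrolyses to the aldehyde; the neopentyl aldehyde cannot enolise.

Step 3
Reactants: 6 5-chloro-2,2-dimethylpentanal
Product: 7 6-chloro-3,3-dimethylhex-1-ene
Conditions: Ph3PCH3Br, KOt-Bu, THF, 0 °C → rt
Reagents that add atoms: methyltriphenylphosphonium bromide, C[P+](c1ccccc1)(c1ccccc1)c1ccccc1.[Br-]
Why: Wittig methylenation of the non-enolisable aldehyde should install the vinyl group (C5=C6) next to the quaternary carbon.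

Step 4
Reactants: 7 6-chloro-3,3-dimethylhex-1-ene
Product: 8 6-iodo-3,3-dimethylhex-1-ene
Conditions: NaI, acetone, reflux
Reagents that add atoms: sodium iodide, [Na+].[I-]
Why: Finkelstein halide exchange on the unhindered primary chloride should give the iodide needed for enolate alkylation.

Step 5
Reactants: 9 (2R,5R)-2,5-dimethylpyrrolidine
Product: 10 1-[(2R,5R)-2,5-dimethylpyrrolidin-1-yl]propan-1-one
Conditions: propionyl chloride, Et3N, CH2Cl2, 0 °C
Reagents that add atoms: propionyl chloride, CCC(Cl)=O
Why: N-Acylation of the secondary amine with the acid chloride attaches the C2-symmetric auxiliary that will later control the cycloaddition.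

Step 6
Reactants: 10 1-[(2R,5R)-2,5-dimethylpyrrolidin-1-yl]propan-1-one; 8 6-iodo-3,3-dimethylhex-1-ene
Product: 12 1-[(2R,5R)-2,5-dimethylpyrrolidin-1-yl]-2,6,6-trimethyloct-7-en-1-one (either configuration at C2 of the chain), via lithium enolate 11 (not isolated)
Conditions: LiN(i-Pr)2, THF, −78 °C; then 8, −78 → 0 °C
Reagents that add atoms: none
Why: Amide enolate alkylation (SN2) with the primary iodide should join C1 to C10; the new α-centre need not be controlled because it becomes sp2 in step 7.

Step 7
Reactants: 12 1-[(2R,5R)-2,5-dimethylpyrrolidin-1-yl]-2,6,6-trimethyloct-7-en-1-one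
Product: 15 (1S,6R)-2,2,6-trimethylbicyclo[4.2.0]octan-7-one (cis-fused; C7=O next to the methyl-bearing bridgehead), via keteniminium triflate 13 (not isolated), via cyclobutaniminium triflate 14 (not isolated)
Conditions: Tf2O, 2,4,6-collidine, ClCH2CH2Cl, 0 °C → reflux; then H2O, NaHCO3
Reagents that add atoms: water, O
Why: Intramolecular keteniminium–alkene [2+2] cycloaddition should join the electrophilic iminium carbon (C7) to the terminal alkene carbon (C6) and the ketene carbon (C10) to C5, closing ring A and the cyclobutane at once with the cis fusion that suprafacial addition enforces, while the C2-symmetric pyrrolidine selects the face of C10=C7 and so sets C5 (and C10) in absolute terms; hydrolysis frees the ketone and returns the auxiliary.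

Step 8
Reactants: 16 pent-3-yn-1-ol
Product: 17 pent-3-yn-1-yl 4-methylbenzenesulfonate
Conditions: TsCl, Et3N, DMAP (cat.), CH2Cl2, 0 °C → rt
Reagents that add atoms: p-toluenesulfonyl chloride, Cc1ccc(cc1)S(Cl)(=O)=O
Why: Sulfonylation of the primary alcohol provides the leaving group for step 10.

Step 9
Reactants: 17 pent-3-yn-1-yl 4-methylbenzenesulfonate
Product: 19 (E)-4-iodopent-3-en-1-yl 4-methylbenzenesulfonate, via alkenylzirconocene 18 (not isolated)
Conditions: Cp2Zr(H)Cl (2 equiv), THF, rt → 45 °C; then I2, 0 °C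
Reagents that add atoms: iodine, [I][I]
Why: Hydrozirconation is a syn addition, and excess reagent equilibrates zirconium to the methyl-bearing alkyne carbon, so iodinolysis with retention should give the (E)-2-iodoalkene (methyl cis to the chain).

Step 10
Reactants: 19 (E)-4-iodopent-3-en-1-yl 4-methylbenzenesulfonate
Product: 20 (E)-(6-iodohept-5-en-1-yn-1-yl)trimethylsilane
Conditions: ethynyltrimethylsilane, n-BuLi, THF, −78 °C; then 19, DMPU, −78 °C → rt
Reagents that add atoms: ethynyltrimethylsilane, C#C[Si](C)(C)C
Why: SN2 displacement of the primary tosylate by the lithium acetylide adds C13–C14 as a silyl-protected alkyne without touching the vinyl iodide or its geometry.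

Step 11
Reactants: 20 (E)-(6-iodohept-5-en-1-yn-1-yl)trimethylsilane; 15 (1S,6R)-2,2,6-trimethylbicyclo[4.2.0]octan-7-one
Product: 22 (1S,6R)-2,2,6-trimethyl-7-[(2E)-7-(trimethylsilyl)hept-2-en-6-yn-2-yl]bicyclo[4.2.0]octan-7-ol (carbinol configuration not controlled), via alkenyllithium 21 (not isolated)
Conditions: t-BuLi (2 equiv), Et2O, −78 °C; then 15, −78 → 0 °C; H2O
Reagents that add atoms: none
Why: Iodine–lithium exchange proceeds with retention of alkene geometry and 1,2-addition to the strained, poorly enolisable cyclobutanone should give the tertiary alkenyl carbinol; either carbinol epimer serves because C7 becomes sp2 in the next step.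

Step 12
Reactants: 22 (1S,6R)-2,2,6-trimethyl-7-[(2E)-7-(trimethylsilyl)hept-2-en-6-yn-2-yl]bicyclo[4.2.0]octan-7-ol
Product: 27 (8ξ)-14-(trimethylsilyl)-15,16-dinorlabd-13-yn-7-one (trans-decalin: 5α-H, 9α-H, 10β-CH3; C8 epimers), via alkoxy radical 23 (not isolated), via ring-opened tertiary radical 24 (not isolated), via α-keto radical 25 (not isolated), via collidinium enolate 26 (not isolated)
Conditions: [Ir(dF(CF3)ppy)2(5,5'-d(CF3)bpy)]PF6 (2 mol%), 2,4,6-collidine, CH2Cl2, blue LEDs, rt
Reagents that add atoms: none
Why: Excited trivalent iridium and collidine remove a proton and an electron from the O–H bond of 22 (proton-coupled electron transfer), and the alkoxy radical 23 cleaves the strained C7–C10 bond to give the tertiary C10 radical 24, tethered through C5–C6 to the E-enone C7(=O)–C8(CH3)=C9; addition of C10 to C9 closes ring B as the α-keto radical 25, which divalent iridium reduces to enolate 26 and collidinium protonates, so the net change is a redox-neutral two-carbon expansion of the four-membered ring (C7, C6, C5, C10) to the six-membered ring. The closest known reaction type is the photocatalytic alkoxy-radical ring expansion of 1-alkenylcycloalkanols in its n+2 (endo) mode, and the closure itself matches the second ring closure of a radical polyene cyclisation. Ring B closes 6-endo-trig through a chair transition state. C10 is set by the C5 stereocentre, the only one carried through the planar radical: C9 should bond to the face of C10 opposite to C6, so that both ring-B bonds are equatorial on ring A and the methyl group becomes axial (trans-decalin); C9 is set by the E geometry of C8=C9, which places the side chain pseudo-equatorial and H-9 axial. The step needs β-scission toward C10 and not C6 (tertiary versus primary radical), endo and not 5-exo closure (attack at C9 gives a tertiary α-keto radical, attack at C8 a secondary alkyl radical) and no further cyclisation of 25, which is why the side chain ends in an alkynylsilane and not yet in the trisubstituted alkene.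

Step 13
Reactants: 27 (8ξ)-14-(trimethylsilyl)-15,16-dinorlabd-13-yn-7-one
Product: 29 14-(trimethylsilyl)-15,16-dinorlabd-7-en-13-yn-7-yl trifluoromethanesulfonate, via bromomagnesium enolate 28 (not isolated)
Conditions: i-Pr2NMgBr, Et2O, reflux; then PhNTf2, rt
Reagents that add atoms: N-phenylbis(trifluoromethanesulfonimide), O=S(=O)(N(c1ccccc1)S(=O)(=O)C(F)(F)F)C(F)(F)F
Why: Equilibrating enolisation with the magnesium amide should favour the more substituted C7=C8 enolate, and O-triflation fixes the double bond there; both C8 epimers converge because C8 becomes sp2.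

Step 14
Reactants: 29 14-(trimethylsilyl)-15,16-dinorlabd-7-en-13-yn-7-yl trifluoromethanesulfonate
Product: 30 14-(trimethylsilyl)-15,16-dinorlabd-7-en-13-yne
Conditions: Pd(OAc)2 (5 mol%), PPh3, HCO2H, Et3N, DMF, 60 °C
Reagents that add atoms: none
Why: Palladium-catalysed formate hydrogenolysis of the enol triflate (oxidative addition to zerovalent palladium, formate exchange, decarboxylation, reductive elimination) replaces OTf by H without moving the C7=C8 double bond; the silylated alkyne is inert.

Step 15
Reactants: 30 14-(trimethylsilyl)-15,16-dinorlabd-7-en-13-yne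
Product: 31 15,16-dinorlabd-7-en-13-yne
Conditions: K2CO3, MeOH, rt
Reagents that add atoms: none
Why: Methanolysis of the alkynyl C–Si bond (protodesilylation) frees the terminal alkyne.

Step 16
Reactants: 31 15,16-dinorlabd-7-en-13-yne
Product: 34 (5S,9S,10S)-labda-7,13E-dien-15-ol, via alkenylalane 32 (not isolated), via lithium aluminate 33 (not isolated)
Conditions: Me3Al, Cp2ZrCl2 (25 mol%), CH2Cl2, rt; then n-BuLi, THF, −78 °C; (CH2O)n, rt; 1 M HCl
Reagents that add atoms: trimethylaluminium, C[Al](C)C; paraformaldehyde (as formaldehyde), C=O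
Why: Zirconium-catalysed carboalumination (Negishi) adds CH3 and Al syn across the terminal alkyne with methyl on the internal carbon, and hydroxymethylation of the aluminate with retention should give the E-trisubstituted allylic alcohol; the hindered C7=C8 alkene does not react.

Step 17
Reactants: 34 (5S,9S,10S)-labda-7,13E-dien-15-ol (2 equiv); 35 malonic acid
Product: 37 bis[(5S,9S,10S)-labda-7,13E-dien-15-yl] malonate, via malonate half-ester 36 (not isolated)
Conditions: DCC, DMAP (cat.), CH2Cl2, 0 °C → rt
Reagents that add atoms: none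
Why: Steglich esterification acylates the primary allylic alcohol twice under neutral conditions that leave both trisubstituted alkenes and all stereocentres untouched.

**Compound list**

1 | isobutyronitrile | CC(C)C#N | starting material
2 | 1-bromo-3-chloropropane | ClCCCBr | starting material
3 | lithiated isobutyronitrile | [Li]C(C)(C)C#N | intermediate (not isolated)
4 | 5-chloro-2,2-dimethylpentanenitrile | N#CC(C)(C)CCCCl | intermediate
5 | N-(diisobutylalumino)-5-chloro-2,2-dimethylpentan-1-imine | CC(C)C[Al](CC(C)C)N=CC(C)(C)CCCCl | intermediate (not isolated)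
6 | 5-chloro-2,2-dimethylpentanal | O=CC(C)(C)CCCCl | intermediate
7 | 6-chloro-3,3-dimethylhex-1-ene | C=CC(C)(C)CCCCl | intermediate
8 | 6-iodo-3,3-dimethylhex-1-ene | C=CC(C)(C)CCCI | intermediate
9 | (2R,5R)-2,5-dimethylpyrrolidine | C[C@@H]1CC[C@@H](C)N1 | starting material
10 | 1-[(2R,5R)-2,5-dimethylpyrrolidin-1-yl]propan-1-one | CCC(=O)N1[C@H](C)CC[C@H]1C | intermediate
11 | lithium (Z)-enolate of 10 | C/C=C(\O[Li])N1[C@H](C)CC[C@H]1C | intermediate (not isolated)
12 | 1-[(2R,5R)-2,5-dimethylpyrrolidin-1-yl]-2,6,6-trimethyloct-7-en-1-one (C2 of chain unassigned) | C=CC(C)(C)CCCC(C)C(=O)N1[C@H](C)CC[C@H]1C | intermediate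
13 | (2R,5R)-2,5-dimethyl-1-(2,6,6-trimethylocta-1,7-dien-1-ylidene)pyrrolidinium triflate (keteniminium salt) | C=CC(C)(C)CCCC(C)=C=[N+]1[C@H](C)CC[C@H]1C.[O-]S(=O)(=O)C(F)(F)F | intermediate (not isolated)
14 | (2R,5R)-2,5-dimethyl-1-[(1S,6R)-2,2,6-trimethylbicyclo[4.2.0]octan-7-ylidene]pyrrolidinium triflate | C[C@@H]1CC[C@@H](C)[N+]1=C1C[C@H]2C(C)(C)CCC[C@@]12C.[O-]S(=O)(=O)C(F)(F)F | intermediate (not isolated)
15 | (1S,6R)-2,2,6-trimethylbicyclo[4.2.0]octan-7-one (cis-fused) | O=C1C[C@H]2C(C)(C)CCC[C@@]12C | intermediate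
16 | pent-3-yn-1-ol | CC#CCCO | starting material
17 | pent-3-yn-1-yl 4-methylbenzenesulfonate | CC#CCCOS(=O)(=O)c1ccc(C)cc1 | intermediate
18 | chlorobis(cyclopentadienyl)[(E)-5-(tosyloxy)pent-2-en-2-yl]zirconium | C/C(=C\CCOS(=O)(=O)c1ccc(C)cc1)[Zr](Cl)(C1C=CC=C1)C1C=CC=C1 | intermediate (not isolated)
19 | (E)-4-iodopent-3-en-1-yl 4-methylbenzenesulfonate | C/C(I)=C\CCOS(=O)(=O)c1ccc(C)cc1 | intermediate
20 | (E)-(6-iodohept-5-en-1-yn-1-yl)trimethylsilane | C/C(I)=C\CCC#C[Si](C)(C)C | intermediate
21 | [(Z)-7-(trimethylsilyl)hept-2-en-6-yn-2-yl]lithium (geometry of 20 retained) | C/C([Li])=C\CCC#C[Si](C)(C)C | intermediate (not isolated)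
22 | (1S,6R)-2,2,6-trimethyl-7-[(2E)-7-(trimethylsilyl)hept-2-en-6-yn-2-yl]bicyclo[4.2.0]octan-7-ol (C7 unassigned) | C/C(=C\CCC#C[Si](C)(C)C)C1(O)C[C@H]2C(C)(C)CCC[C@@]12C | intermediate
23 | alkoxy radical of 22 | C/C(=C\CCC#C[Si](C)(C)C)C1([O])C[C@H]2C(C)(C)CCC[C@@]12C | intermediate (not isolated)
24 | (E)-1-[(1R)-2,2,6-trimethylcyclohexan-6-yl radical]-3-methyl-8-(trimethylsilyl)oct-3-en-7-yn-2-one (tertiary C10 radical) | C/C(=C\CCC#C[Si](C)(C)C)C(=O)C[C@H]1C(C)(C)CCC[C]1C | intermediate (not isolated)
25 | 7-oxo-14-(trimethylsilyl)-15,16-dinorlabd-13-yn-8-yl radical | C[C]1C(=O)C[C@H]2C(C)(C)CCC[C@]2(C)[C@H]1CCC#C[Si](C)(C)C | intermediate (not isolated)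
26 | collidinium 14-(trimethylsilyl)-15,16-dinorlabd-7-en-13-yn-7-olate | CC1=C([O-])C[C@H]2C(C)(C)CCC[C@]2(C)[C@H]1CCC#C[Si](C)(C)C.Cc1cc(C)[nH+]c(C)c1 | intermediate (not isolated)
27 | (8ξ)-14-(trimethylsilyl)-15,16-dinorlabd-13-yn-7-one (5α-H, 9α-H, 10β-CH3) | CC1C(=O)C[C@H]2C(C)(C)CCC[C@]2(C)[C@H]1CCC#C[Si](C)(C)C | intermediate
28 | bromomagnesium 14-(trimethylsilyl)-15,16-dinorlabd-7-en-13-yn-7-olate | CC1=C(O[Mg]Br)C[C@H]2C(C)(C)CCC[C@]2(C)[C@H]1CCC#C[Si](C)(C)C | intermediate (not isolated)
29 | 14-(trimethylsilyl)-15,16-dinorlabd-7-en-13-yn-7-yl trifluoromethanesulfonate | CC1=C(OS(=O)(=O)C(F)(F)F)C[C@H]2C(C)(C)CCC[C@]2(C)[C@H]1CCC#C[Si](C)(C)C | intermediate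
30 | 14-(trimethylsilyl)-15,16-dinorlabd-7-en-13-yne | CC1=CC[C@H]2C(C)(C)CCC[C@]2(C)[C@H]1CCC#C[Si](C)(C)C | intermediate
31 | 15,16-dinorlabd-7-en-13-yne | CC1=CC[C@H]2C(C)(C)CCC[C@]2(C)[C@H]1CCC#C | intermediate
32 | (E)-alkenyl(dimethyl)alane from 31 (CH3 and Al cis) | CC1=CC[C@H]2C(C)(C)CCC[C@]2(C)[C@H]1CC/C(C)=C/[Al](C)C | intermediate (not isolated)
33 | lithium butyl(dimethyl)alkenylaluminate from 32 | CC1=CC[C@H]2C(C)(C)CCC[C@]2(C)[C@H]1CC/C(C)=C/[Al-](C)(C)CCCC.[Li+] | intermediate (not isolated)
34 | (5S,9S,10S)-labda-7,13E-dien-15-ol | CC1=CC[C@H]2C(C)(C)CCC[C@]2(C)[C@H]1CC/C(C)=C/CO | intermediate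
35 | malonic acid | OC(=O)CC(=O)O | starting material
36 | (5S,9S,10S)-labda-7,13E-dien-15-yl hydrogen malonate | CC1=CC[C@H]2C(C)(C)CCC[C@]2(C)[C@H]1CC/C(C)=C/COC(=O)CC(=O)O | intermediate (not isolated)
37 | bis[(5S,9S,10S)-labda-7,13E-dien-15-yl] malonate (CNP0113044.1) | CC1=CC[C@H]2C(C)(C)CCC[C@]2(C)[C@H]1CC/C(C)=C/COC(=O)CC(=O)OC/C=C(\C)CC[C@H]1C(C)=CC[C@H]2C(C)(C)CCC[C@]12C | target

**Step count**

Total: 17 steps. Longest linear sequence: 13 steps (steps 1–4, 6, 7, 11–17).

**Steps most likely to fail**

Step 12. The tertiary C10 radical may be quenched before it closes the ring, the O–H homolysis of the hindered tertiary alcohol may be slow, or the closure may lose facial control at C10. The fallback sets out from 22 and returns at 29, and it keeps the two-carbon expansion of the same four-membered ring but runs it thermally. 22 is silylated (TMSCl, imidazole) to its trimethylsilyl ether F1. Flash vacuum thermolysis (about 400 °C) brings about the thermal vinylcyclobutane-to-cyclohexene [1,3] rearrangement and should give the ring-expanded trimethylsilyl enol ether F2, with the oxygenated double bond already at C7=C8. MeLi cleaves F2 to the lithium enolate F3, which PhNTf2 converts to 29, so the ketone and step 13 are bypassed.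

Step 7. The auxiliary may discriminate poorly between the two faces of the keteniminium, leaving the ketone with too little enantiomeric purity. The fallback sets out from 8 and returns at 15 by classical resolution. 8 alkylates 1-(pyrrolidin-1-yl)propan-1-one (lithium diisopropylamide) to the amide F4. Tf2O/collidine followed by water gives the racemic cis ketone F5, and LiBH(s-Bu)3 reduces it to the racemic cyclobutanol F6. Esterification with (S)-2-methoxy-2-phenylacetic acid (DCC, DMAP) gives two diastereomeric esters, the ester of the (1S,6R) series F7 and its diastereomer F8, which are separated by chromatography. LiOH cleaves F7 to the enantiopure cyclobutanol F9, and Dess–Martin oxidation returns 15.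

Step 13. Enolisation toward C6 may compete, which would place the triflate, and later the double bond, at C6=C7. The fallback sets out from 27 and returns at 30 without an enolate. 27, equilibrated at C8 with NaOMe to the equatorial methyl epimer, is reduced from the equatorial side with LiBH(s-Bu)3 to the axial 7α-alcohol F10. POCl3/pyridine then effects anti elimination through the axial 8β-hydrogen and should give the trisubstituted alkene 30.

**Further compounds**

F1 | step 12 | trimethylsilyl ether of 22 | C/C(=C\CCC#C[Si](C)(C)C)C1(O[Si](C)(C)C)C[C@H]2C(C)(C)CCC[C@@]12C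
F2 | step 12 | 7-(trimethylsilyloxy)-14-(trimethylsilyl)-15,16-dinorlabd-7-en-13-yne | CC1=C(O[Si](C)(C)C)C[C@H]2C(C)(C)CCC[C@]2(C)[C@H]1CCC#C[Si](C)(C)C
F3 | step 12 | lithium 14-(trimethylsilyl)-15,16-dinorlabd-7-en-13-yn-7-olate | CC1=C(O[Li])C[C@H]2C(C)(C)CCC[C@]2(C)[C@H]1CCC#C[Si](C)(C)C
F4 | step 7 | 2,6,6-trimethyl-1-(pyrrolidin-1-yl)oct-7-en-1-one | C=CC(C)(C)CCCC(C)C(=O)N1CCCC1
F5 | step 7 | racemic cis-2,2,6-trimethylbicyclo[4.2.0]octan-7-one | O=C1CC2C(C)(C)CCCC12C
F6 | step 7 | racemic cis-2,2,6-trimethylbicyclo[4.2.0]octan-7-ol | OC1CC2C(C)(C)CCCC12C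
F7 | step 7 | (1S,6R)-2,2,6-trimethylbicyclo[4.2.0]octan-7-yl (S)-2-methoxy-2-phenylacetate | CO[C@H](C(=O)OC1C[C@H]2C(C)(C)CCC[C@@]12C)c1ccccc1
F8 | step 7 | (1R,6S)-2,2,6-trimethylbicyclo[4.2.0]octan-7-yl (S)-2-methoxy-2-phenylacetate | CO[C@H](C(=O)OC1C[C@@H]2C(C)(C)CCC[C@]12C)c1ccccc1
F9 | step 7 | (1S,6R)-2,2,6-trimethylbicyclo[4.2.0]octan-7-ol | OC1C[C@H]2C(C)(C)CCC[C@@]12C
F10 | step 13 | (7α,8α-methyl)-14-(trimethylsilyl)-15,16-dinorlabd-13-yn-7-ol (axial 7α-OH, 8β-H) | C[C@@H]1[C@H](O)C[C@H]2C(C)(C)CCC[C@]2(C)[C@H]1CCC#C[Si](C)(C)C
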